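Retrosynthetic overview
1. The 4(15)-methylene is made last by dehydrating a tertiary C4 alcohol; before that the trans-1,10- and cis-2,3-oxiranes come from peracid epoxidation of a (1(10)E,2Z)-diene beside that alcohol, and the angelate is placed on O8.
2. The gamma-lactone C6–O bond is closed with inversion by a C7 acetic acid arm; O8 is carried as a C8–Si bond until the lactone exists.
3. The strategy rests on the run O–C6–C7–C8–C9–C10(C14)=C1 of the ten-membered ring, which is the retron of a cyclodec-5-enone: cutting C8–C9 and rejoining C1–C6 gives a trans-1,2-dialkenylcyclohexenol (anionic oxy-Cope), and C7–C11 goes back to alkylation of the resulting enolate in the same flask.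
4. The six-membered ring (C1 to C6 with C9, C10, C14, C15) is (R)-carvone, whose ring alkene ends as the Z C2=C3 bond; C7 and C8 arrive as a silylvinyl cerium reagent.
5. Ring order: carvone cyclohexene, dioxolane on O4/O5, ten-membered carbocycle by four-atom ring expansion, gamma-lactone, then the two oxiranes.

Key step: step 13

Remark on the chemistry: germacrane numbering is used for every intermediate (in carvone: C5 carbonyl, C4 methyl-bearing alkene carbon, C3 alkene CH, C2 ring CH2, C1 isopropenyl-bearing carbon, C6 the other CH2); the target has O6 trans to the C7 arm and on the face opposite O5, whereas zinc-chelate reduction of the C6 ketone should place O6 on the O5 side, so the lactone is closed with inversion at C6 from an allyl ester arm.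

Step 1
Reactants: 1 (R)-(−)-carvone
Product: 3 carvone trimethylsilyl dienol ether, via lithium dienolate 2 (not isolated)
Conditions: LiN(iPr)2 (LDA), THF, −78 °C; Me3SiCl, −78 °C to rt; pentane, filtration
Reagents that add atoms: chlorotrimethylsilane, C[Si](C)(C)Cl
Why: Kinetic deprotonation of the enone at the alpha' CH2 (C6) followed by O-silylation should give the cross-conjugated dienol ether without touching C1.

Step 2
Reactants: 3 carvone trimethylsilyl dienol ether
Product: 5 trans-6-hydroxycarvone, via trans-6-(trimethylsilyloxy)carvone 4 (not isolated)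
Conditions: mCPBA, NaHCO3, hexane–CH2Cl2, −15 °C; then 1 M HCl, THF, 0 °C
Reagents that add atoms: meta-chloroperbenzoic acid, OOC(=O)c1cccc(Cl)c1
Why: Rubottom oxidation, in which the peracid should attack the electron-rich enol ether alkene (not the isopropenyl group) anti to the neighbouring isopropenyl substituent, so that silyl migration and hydrolysis leave the C6 hydroxyl trans to it.

Step 3
Reactants: 5 trans-6-hydroxycarvone
Product: 6 trans-6-(tert-butyldimethylsilyloxy)carvone
Conditions: t-BuMe2SiCl, imidazole, DMF, rt
Reagents that add atoms: tert-butylchlorodimethylsilane, CC(C)(C)[Si](C)(C)Cl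
Why: Ordinary silylation of the secondary alpha-ketol, which should proceed without change at C6 since the trans isomer is also the more stable one.

Step 4
Reactants: 6 trans-6-(tert-butyldimethylsilyloxy)carvone
Product: 7 allylic C5 alcohol (OH cis to isopropenyl)
Conditions: NaBH4, CeCl3·7H2O, MeOH, −78 °C
Reagents that add atoms: none
Why: Luche 1,2-reduction, where axial hydride attack on the half-chair with equatorial isopropenyl and silyloxy groups should give the equatorial C5 alcohol, cis to isopropenyl (as in carvone to cis-carveol) and trans to O6.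

Step 5
Reactants: 7 allylic C5 alcohol
Product: 8 3,4-epoxy alcohol (oxirane on the C5–OH face)
Conditions: VO(acac)2 (cat.), t-BuOOH, CH2Cl2, 0 °C to rt
Reagents that add atoms: tert-butyl hydroperoxide, CC(C)(C)OO
Why: Vanadium-alkoxide-directed epoxidation should deliver oxygen to C3=C4 from the C5 hydroxyl face only and leave the isopropenyl alkene, which fixes C4–O cis to C5–O.

Step 6
Reactants: 8 3,4-epoxy alcohol
Product: 9 C3 phenylselenide 4,5-diol
Conditions: PhSeSePh, NaBH4, EtOH, rt to 60 °C
Reagents that add atoms: diphenyl diselenide, c1ccc(cc1)[Se][Se]c1ccccc1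
Why: Selenolate should open the oxirane at the secondary carbon C3 with inversion (trans-diaxial opening through the chair that keeps isopropenyl, O5 and O6 equatorial), leaving the tertiary C4 carbinol configuration untouched.

Step 7
Reactants: 9 C3 phenylselenide 4,5-diol
Product: 11 cis-4,5-diol with C2=C3 alkene, via selenoxide 10 (not isolated)
Conditions: 30% H2O2, pyridine, CH2Cl2, 0 °C to rt
Reagents that add atoms: none
Why: Selenoxide syn-elimination can only run towards C2 because C4 carries no hydrogen, which should give the transposed tertiary allylic alcohol with the ring alkene at C2=C3.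

Step 8
Reactants: 11 cis-4,5-diol with C2=C3 alkene
Product: 12 4,5-acetonide 6-silyl ether
Conditions: 2-methoxypropene, PPTS (cat.), CH2Cl2, 0 °C
Reagents that add atoms: 2-methoxypropene, COC(C)=C
Why: The cis diol should close to the dioxolane under acid mild enough not to ionise the tertiary allylic C4–O bond.

Step 9
Reactants: 12 4,5-acetonide 6-silyl ether
Product: 13 4,5-acetonide C6 alcohol
Conditions: Bu4NF, THF, 0 °C to rt
Reagents that add atoms: none
Why: Fluoride cleavage of the secondary silyl ether should leave the acetonide and both alkenes untouched.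

Step 10
Reactants: 13 4,5-acetonide C6 alcohol
Product: 14 acetonide-protected 1-isopropenylcyclohex-2-en-6-one
Conditions: Dess–Martin periodinane, NaHCO3, CH2Cl2, 0 °C; used at once
Reagents that add atoms: none
Why: Buffered neutral Dess–Martin oxidation should give the ketone without enolising C1–H (alpha to the carbonyl and doubly allylic), so C1 keeps its configuration and neither alkene moves into conjugation.

Step 11
Reactants: 15 trans-1,2-bis(tributylstannyl)ethene
Product: 17 (E)-1-(benzyldimethylsilyl)-2-(tributylstannyl)ethene, via (E)-2-(tributylstannyl)vinyllithium 16 (not isolated)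
Conditions: n-BuLi (1.0 equiv), THF, −78 °C; BnMe2SiCl, −78 °C to rt
Reagents that add atoms: benzylchlorodimethylsilane, C[Si](C)(Cl)Cc1ccccc1
Why: Tin–lithium exchange of one stannyl group with retention of alkene geometry and silylation of the vinyllithium should give the E silyl stannyl ethene.

Step 12
Reactants: 17 (E)-1-(benzyldimethylsilyl)-2-(tributylstannyl)ethene; 14 acetonide-protected 1-isopropenylcyclohex-2-en-6-one
Product: 20 trans-1,2-dialkenyl cyclohexenol, via (E)-2-(benzyldimethylsilyl)vinyllithium 18 (not isolated), via vinylcerium dichloride 19 (not isolated)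
Conditions: n-BuLi, THF, −78 °C; anhydrous CeCl3, THF, −78 °C; then 14, −78 °C
Reagents that add atoms: none
Why: Tin–lithium exchange with retention, transmetalation to the weakly basic organocerium and 1,2-addition to the enolisable ketone by equatorial attack on the face opposite the isopropenyl group and the pseudoaxial C4–O bond should set C6 with the silylvinyl group trans to isopropenyl (both equatorial) and the hydroxyl axial.

Step 13
Reactants: 20 trans-1,2-dialkenyl cyclohexenol; 21 allyl bromoacetate
Product: 24 (1(10)E,2Z)-cyclodecadien-6-one with C7 allyl acetate arm, via potassium alkoxide 22 (not isolated), via potassium enolate 23 (not isolated)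
Conditions: KN(SiMe3)2 (KHMDS, 1.05 equiv), 18-crown-6, THF, −78 to 0 °C; then 21, −78 °C
Reagents that add atoms: none
Why: Deprotonation gives alkoxide 22, whose C1–C6 bond (alpha to O−, doubly allylic) breaks while C8–C9 forms in a chair [3,3] shift through the two exocyclic alkenyl groups, and the resulting C6=C7 enolate 23 is then C-alkylated at C7 by the bromoacetate (C7–C11). The closest known reaction type is the anionic oxy-Cope ring expansion of trans-1,2-dialkenylcyclohexanols to (E)-cyclodec-5-enones with alkylation of the enolate in the same flask. The ten-membered ring is not closed end to end but arises by four-atom sigmatropic ring expansion of the cyclohexene, so no medium-ring cyclisation entropy is paid. C8 is set by the chair, in which the E silyl group is equatorial and C9 bonds to the face fixed by C1 and C6 of 20; the C1(10) alkene should come out E because the ring bonds at C1 and C6 are equatorial on that chair; and C7 is set by alkylation on the outer face of the ring enolate, anti to the C8 silyl group. The step needs the chair through the isopropenyl group and not a boat through the ring C2=C3 alkene or a fragmentation–recombination path, and the trans-diequatorial alkenyl groups of 20, low temperature and a crown-separated potassium ion should secure this. Silicon at C8 leaves the enolate without a beta leaving group, so it should survive to be trapped cold before it can equilibrate towards C5.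

Step 14
Reactants: 24 (1(10)E,2Z)-cyclodecadien-6-one with C7 allyl acetate arm
Product: 25 C6 alcohol with O6 cis to O5 and to the C7 arm
Conditions: Zn(BH4)2, Et2O, −30 °C; pH 7 buffer; crude used directly
Reagents that add atoms: none
Why: Cram-chelate-controlled reduction in which zinc bridges the C6 carbonyl and the C5 dioxolane oxygen, the ring then lies on the C4 side of the carbonyl plane and hydride should enter from the open H5 side (also anti to C8 in the Felkin–Anh sense at C7), giving the C6 epimer needed for closure with inversion while the allyl ester is not reduced.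

Step 15
Reactants: 25 C6 alcohol
Product: 26 C6 mesylate
Conditions: MsCl, Et3N, CH2Cl2, −10 °C
Reagents that add atoms: methanesulfonyl chloride, CS(=O)(=O)Cl
Why: Sulfene-type mesylation should activate the hindered secondary alcohol with retention and quickly enough at low temperature to forestall closure to the cis-lactone.

Step 16
Reactants: 26 C6 mesylate
Product: 28 trans-fused 6,12-lactone with C8 silane, via mesyloxy acid 27 (not isolated)
Conditions: Pd(PPh3)4 (5 mol %), morpholine, THF, rt; then 50 °C
Reagents that add atoms: none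
Why: Allyl transfer from the ester to morpholine through a pi-allyl complex of zerovalent palladium frees the carboxylate under neutral conditions, and its 5-exo-tet SN2 attack on the C6 mesylate should close the gamma-lactone with inversion, so that O6 ends trans to the C7 arm and opposite to O5.

Step 17
Reactants: 28 trans-fused 6,12-lactone with C8 silane
Product: 30 8-hydroxy 6,12-lactone, via fluorosilane 29 (not isolated)
Conditions: Bu4NF, THF, 0 °C; then KHCO3, 30% H2O2, MeOH–THF, rt, short reaction time
Reagents that add atoms: hydrogen peroxide, OO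
Why: Tamao–Fleming oxidation, in which fluoride cleaves the benzyl–silicon bond and peroxide-induced 1,2-shift of C8 from silicon to oxygen proceeds with retention, should put the hydroxyl where silicon was; it is run before the methylene lactone exists so that no Michael acceptor meets fluoride or hydroperoxide, and kept brief and bicarbonate-buffered so the lactone stays on O6.

Step 18
Reactants: 30 8-hydroxy 6,12-lactone
Product: 31 8-triethylsilyloxy 6,12-lactone
Conditions: Et3SiCl, imidazole, DMF, 0 °C
Reagents that add atoms: chlorotriethylsilane, CC[Si](Cl)(CC)CC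
Why: Near-neutral silylation should cap O8 before the strongly basic step and so exclude alkoxide-driven translactonisation to O8.

Step 19
Reactants: 31 8-triethylsilyloxy 6,12-lactone
Product: 33 C11 dimethylaminomethyl lactone, via lithium lactone enolate 32 (not isolated)
Conditions: LiN(iPr)2 (LDA), THF, −78 °C; Eschenmoser's salt, −78 °C to rt
Reagents that add atoms: dimethylmethylideneammonium iodide (Eschenmoser's salt), C=[N+](C)C.[I-]
Why: Enolisation of the gamma-lactone at C11 (its only acidic C–H, with no beta leaving group) and Mannich reaction with the iminium salt should give the amine, whose new C11 centre is removed in step 20.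

Step 20
Reactants: 33 C11 dimethylaminomethyl lactone
Product: 35 alpha-methylene lactone 8-silyl ether, via trimethylammonium iodide 34 (not isolated)
Conditions: MeI, MeOH, rt; then NaHCO3, CH2Cl2–H2O, rt
Reagents that add atoms: none
Why: Exhaustive N-methylation followed by E1cB loss of trimethylamine under bicarbonate should give the exocyclic C11=C13 alkene.

Step 21
Reactants: 35 alpha-methylene lactone 8-silyl ether
Product: 36 8-hydroxy alpha-methylene lactone
Conditions: HF·pyridine, pyridine, THF, 0 °C
Reagents that add atoms: none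
Why: Pyridine-buffered HF should cleave the secondary triethylsilyl ether while acetonide, lactone and Michael acceptor survive.

Step 22
Reactants: 36 8-hydroxy alpha-methylene lactone; 37 angelic acid
Product: 39 8-O-angelate acetonide, via mixed anhydride 38 (not isolated)
Conditions: 2,4,6-trichlorobenzoyl chloride, Et3N, toluene, rt; then 36, 75 °C (no DMAP)
Reagents that add atoms: none
Why: Yamaguchi-type acylation through the mixed anhydride without a nucleophilic catalyst (which could add to the enoate and isomerise it to the tiglate) should acylate O8 at the less hindered angeloyl carbonyl with the Z geometry kept, O4 and O5 being still masked.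

Step 23
Reactants: 39 8-O-angelate acetonide
Product: 40 4,5-diol
Conditions: AcOH–H2O–THF (3:1:1), 35 °C
Reagents that add atoms: none
Why: Acetal hydrolysis through the acetone oxocarbenium ion in weak aqueous acid should free the cis diol without ionising the tertiary dienylic C4–O bond or touching the esters.

Step 24
Reactants: 40 4,5-diol
Product: 41 C5 triethylsilyl ether with free tertiary C4–OH
Conditions: Et3SiOTf, 2,6-lutidine, CH2Cl2, −78 °C
Reagents that add atoms: triethylsilyl trifluoromethanesulfonate, CC[Si](CC)(CC)OS(=O)(=O)C(F)(F)F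
Why: A silyl triflate with a hindered non-nucleophilic base at low temperature should silylate only the secondary C5 hydroxyl, and no nucleophilic amine is present that could add to the methylene lactone.

Step 25
Reactants: 41 C5 triethylsilyl ether with free tertiary C4–OH
Product: 43 1,10:2,3-bis-epoxide, via 1,10-monoepoxide 42 (not isolated)
Conditions: mCPBA (2.5 equiv), Na2HPO4, CH2Cl2, 0 °C to rt
Reagents that add atoms: meta-chloroperbenzoic acid, OOC(=O)c1cccc(Cl)c1
Why: Prilezhaev epoxidation should touch only the two electron-rich ring alkenes (not the methylene lactone or the angelate), and with the diene s-trans and roughly perpendicular to the mean ring plane both alkenes show the same outer face, which for C2=C3 is also the face reached by hydrogen bonding from the C4 hydroxyl with the C4 methyl eclipsing the alkene (least allylic strain, threo delivery), so C10, C1, C2 and C3 should be set as required.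

Step 26
Reactants: 43 1,10:2,3-bis-epoxide
Product: 45 4(15)-alkene C5 silyl ether, via sulfamate 44 (not isolated)
Conditions: Burgess reagent, toluene, 50 °C
Reagents that add atoms: none
Why: Burgess dehydration by syn-elimination of the tertiary sulfamate should take a hydrogen from the C15 methyl, because C3 is an oxirane carbon (an alkylidene oxirane would result) and H5 is anti to the C4 oxygen and deactivated by the silyloxy group.

Step 27
Reactants: 45 4(15)-alkene C5 silyl ether
Product: 46 target, EANPDB COMP_00179
Conditions: HF·pyridine, pyridine, THF, 0 °C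
Reagents that add atoms: none
Why: Pyridine-buffered fluoride cleavage of the secondary triethylsilyl ether should free the C5 hydroxyl without opening the allylic oxirane or adding to the methylene lactone.

Compound list
1 | (R)-(−)-carvone | CC1=CC[C@H](CC1=O)C(C)=C | starting material
2 | lithium dienolate of carvone (deprotonated at C6) | CC1=CC[C@H](C=C1[O-])C(C)=C.[Li+] | intermediate
3 | carvone trimethylsilyl dienol ether (C5–OSiMe3, C5=C6 and C3=C4) | CC1=CC[C@H](C=C1O[Si](C)(C)C)C(C)=C | intermediate
4 | trans-6-(trimethylsilyloxy)carvone | CC1=CC[C@@H](C(C)=C)[C@H](O[Si](C)(C)C)C1=O | intermediate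
5 | trans-6-hydroxycarvone (OH trans to isopropenyl) | CC1=CC[C@@H](C(C)=C)[C@H](O)C1=O | intermediate
6 | trans-6-(tert-butyldimethylsilyloxy)carvone | CC1=CC[C@@H](C(C)=C)[C@H](O[Si](C)(C)C(C)(C)C)C1=O | intermediate
7 | allylic alcohol: C5–OH cis to isopropenyl and trans to C6–OTBS, C3=C4 alkene | CC1=CC[C@@H](C(C)=C)[C@H](O[Si](C)(C)C(C)(C)C)[C@H]1O | intermediate
8 | 3,4-epoxide of 7, oxirane on the C5–OH face | C[C@]12O[C@H]1C[C@@H](C(C)=C)[C@H](O[Si](C)(C)C(C)(C)C)[C@H]2O | intermediate
9 | hydroxy selenide: C3–SePh trans to C4–OH, C4–OH cis to C5–OH | C[C@]1(O)[C@H]([Se]c2ccccc2)C[C@@H](C(C)=C)[C@H](O[Si](C)(C)C(C)(C)C)[C@H]1O | intermediate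
10 | selenoxide of 9 | C[C@]1(O)[C@H]([Se](=O)c2ccccc2)C[C@@H](C(C)=C)[C@H](O[Si](C)(C)C(C)(C)C)[C@H]1O | intermediate
11 | cis-4,5-diol with C2=C3 alkene, tertiary C4–OH, C6–OTBS trans to C1-isopropenyl | C[C@]1(O)C=C[C@@H](C(C)=C)[C@H](O[Si](C)(C)C(C)(C)C)[C@H]1O | intermediate
12 | 4,5-acetonide of 11 | C[C@]12C=C[C@@H](C(C)=C)[C@H](O[Si](C)(C)C(C)(C)C)[C@H]1OC(C)(C)O2 | intermediate
13 | 4,5-acetonide C6 alcohol | C[C@]12C=C[C@@H](C(C)=C)[C@H](O)[C@H]1OC(C)(C)O2 | intermediate
14 | acetonide-protected 1-isopropenylcyclohex-2-en-6-one (isopropenyl and both dioxolane oxygens on one face) | O=C1[C@H](C(C)=C)C=C[C@]2(C)OC(C)(C)O[C@H]12 | intermediate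
15 | trans-1,2-bis(tributylstannyl)ethene | CCCC[Sn](CCCC)(CCCC)/C=C/[Sn](CCCC)(CCCC)CCCC | starting material
16 | (E)-2-(tributylstannyl)vinyllithium | [Li]/C=C/[Sn](CCCC)(CCCC)CCCC | intermediate
17 | (E)-1-(benzyldimethylsilyl)-2-(tributylstannyl)ethene | CCCC[Sn](CCCC)(CCCC)/C=C/[Si](C)(C)Cc1ccccc1 | intermediate
18 | (E)-2-(benzyldimethylsilyl)vinyllithium | [Li]/C=C/[Si](C)(C)Cc1ccccc1 | intermediate
19 | (E)-2-(benzyldimethylsilyl)vinylcerium dichloride | Cl[Ce](Cl)/C=C/[Si](C)(C)Cc1ccccc1 | intermediate
20 | tertiary C6 alcohol: E-silylvinyl trans to C1-isopropenyl, OH on the face of isopropenyl and acetonide | O[C@]1(/C=C/[Si](C)(C)Cc2ccccc2)[C@H](C(C)=C)C=C[C@]3(C)OC(C)(C)O[C@H]13 | intermediate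
21 | allyl bromoacetate | C=CCOC(=O)CBr | starting material
22 | potassium alkoxide of 20 | [K+].[O-][C@]1(/C=C/[Si](C)(C)Cc2ccccc2)[C@H](C(C)=C)C=C[C@]3(C)OC(C)(C)O[C@H]13 | intermediate
23 | ten-membered potassium C6=C7 enolate (C5 trans to C8), C8 silane, 1(10)E,2Z-diene, 4,5-acetonide | [K+].[O-]/C1=C\[C@@H]([Si](C)(C)Cc2ccccc2)C/C(C)=C/C=C\[C@]3(C)OC(C)(C)O[C@H]13 | intermediate
24 | (1(10)E,2Z)-cyclodecadien-6-one, C7 CH2CO2allyl trans to C8 SiMe2Bn, 4,5-acetonide | O=C1[C@H](CC(=O)OCC=C)[C@@H]([Si](C)(C)Cc2ccccc2)C/C(C)=C/C=C\[C@]3(C)OC(C)(C)O[C@H]13 | intermediate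
25 | C6 alcohol of 24 with O6 on the side of O5 and of the C7 arm | O[C@@H]1[C@H](CC(=O)OCC=C)[C@@H]([Si](C)(C)Cc2ccccc2)C/C(C)=C/C=C\[C@]3(C)OC(C)(C)O[C@H]13 | intermediate
26 | C6 mesylate of 25 | CS(=O)(=O)O[C@@H]1[C@H](CC(=O)OCC=C)[C@@H]([Si](C)(C)Cc2ccccc2)C/C(C)=C/C=C\[C@]3(C)OC(C)(C)O[C@H]13 | intermediate
27 | mesyloxy carboxylic acid (held as its morpholinium salt) | CS(=O)(=O)O[C@@H]1[C@H](CC(=O)O)[C@@H]([Si](C)(C)Cc2ccccc2)C/C(C)=C/C=C\[C@]3(C)OC(C)(C)O[C@H]13 | intermediate
28 | trans-fused 6,12-lactone, C8 SiMe2Bn, 1(10)E,2Z-diene, 4,5-acetonide | O=C1O[C@H]2[C@H](C1)[C@@H]([Si](C)(C)Cc4ccccc4)C/C(C)=C/C=C\[C@]3(C)OC(C)(C)O[C@@H]32 | intermediate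
29 | C8 fluorodimethylsilyl lactone | O=C1O[C@H]2[C@H](C1)[C@@H]([Si](C)(C)F)C/C(C)=C/C=C\[C@]3(C)OC(C)(C)O[C@@H]32 | intermediate
30 | 8-hydroxy 6,12-lactone (O8 in the place of silicon) | O=C1O[C@H]2[C@H](C1)[C@@H](O)C/C(C)=C/C=C\[C@]3(C)OC(C)(C)O[C@@H]32 | intermediate
31 | 8-triethylsilyloxy 6,12-lactone | O=C1O[C@H]2[C@H](C1)[C@@H](O[Si](CC)(CC)CC)C/C(C)=C/C=C\[C@]3(C)OC(C)(C)O[C@@H]32 | intermediate
32 | lithium enolate of lactone 31 | [Li+].[O-]C1=C[C@@H]2[C@@H](O[Si](CC)(CC)CC)C/C(C)=C/C=C\[C@]3(C)OC(C)(C)O[C@@H]3[C@H]2O1 | intermediate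
33 | C11 dimethylaminomethyl lactone (C11 configuration of no consequence) | CN(C)CC1C(=O)O[C@H]2[C@H]1[C@@H](O[Si](CC)(CC)CC)C/C(C)=C/C=C\[C@]3(C)OC(C)(C)O[C@@H]32 | intermediate
34 | trimethylammonium iodide of 33 | C[N+](C)(C)CC1C(=O)O[C@H]2[C@H]1[C@@H](O[Si](CC)(CC)CC)C/C(C)=C/C=C\[C@]3(C)OC(C)(C)O[C@@H]32.[I-] | intermediate
35 | alpha-methylene lactone, 8-OTES | C=C1C(=O)O[C@H]2[C@H]1[C@@H](O[Si](CC)(CC)CC)C/C(C)=C/C=C\[C@]3(C)OC(C)(C)O[C@@H]32 | intermediate
36 | 8-hydroxy alpha-methylene lactone, 4,5-acetonide | C=C1C(=O)O[C@H]2[C@H]1[C@@H](O)C/C(C)=C/C=C\[C@]3(C)OC(C)(C)O[C@@H]32 | intermediate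
37 | angelic acid, (Z)-2-methylbut-2-enoic acid | C/C=C(/C)C(=O)O | starting material
38 | angelic 2,4,6-trichlorobenzoic mixed anhydride | C/C=C(/C)C(=O)OC(=O)c1c(Cl)cc(Cl)cc1Cl | intermediate
39 | 8-O-angelate, 4,5-acetonide | C=C1C(=O)O[C@H]2[C@H]1[C@@H](OC(=O)/C(C)=C\C)C/C(C)=C/C=C\[C@]3(C)OC(C)(C)O[C@@H]32 | intermediate
40 | 8-O-angelate 4,5-cis-diol | C=C1C(=O)O[C@H]2[C@H]1[C@@H](OC(=O)/C(C)=C\C)C/C(C)=C/C=C\[C@](C)(O)[C@@H]2O | intermediate
41 | C5 triethylsilyl ether, free tertiary C4–OH | C=C1C(=O)O[C@H]2[C@H]1[C@@H](OC(=O)/C(C)=C\C)C/C(C)=C/C=C\[C@](C)(O)[C@@H]2O[Si](CC)(CC)CC | intermediate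
42 | trans-1,10-monoepoxide with Z C2=C3 alkene | C=C1C(=O)O[C@H]2[C@H]1[C@@H](OC(=O)/C(C)=C\C)C[C@@]1(C)O[C@@H]1/C=C\[C@](C)(O)[C@@H]2O[Si](CC)(CC)CC | intermediate
43 | trans-1,10:cis-2,3-bis-epoxide, tertiary C4–OH, C5–OTES | C=C1C(=O)O[C@H]2[C@H]1[C@@H](OC(=O)/C(C)=C\C)C[C@@]1(C)O[C@@H]1[C@H]1O[C@H]1[C@](C)(O)[C@@H]2O[Si](CC)(CC)CC | intermediate
44 | C4 O-sulfamate of 43 (triethylammonium salt) | C=C1C(=O)O[C@H]2[C@H]1[C@@H](OC(=O)/C(C)=C\C)C[C@@]1(C)O[C@@H]1[C@H]1O[C@H]1[C@](C)(OS(=O)(=O)[N-]C(=O)OC)[C@@H]2O[Si](CC)(CC)CC.CC[NH+](CC)CC | intermediate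
45 | 4(15)-alkene bis-epoxide, C5–OTES | C=C1C(=O)O[C@H]2[C@H]1[C@@H](OC(=O)/C(C)=C\C)C[C@@]1(C)O[C@@H]1[C@H]1O[C@H]1C(=C)[C@@H]2O[Si](CC)(CC)CC | intermediate
46 | EANPDB COMP_00179 | C=C1C(=O)O[C@H]2[C@H]1[C@@H](OC(=O)/C(C)=C\C)C[C@@]1(C)O[C@@H]1[C@H]1O[C@H]1C(=C)[C@@H]2O | target

Total step count: 27
Longest linear sequence: 26 steps (steps 1 to 10 and 12 to 27, from 1 to 46); step 11 makes the side fragment 17.

Steps most likely to fail

Step 13. The alkoxide may break heterolytically at the doubly allylic C1–C6 bond into a dienyl anion and a silyl enone that recombine without selectivity, a boat shift through the ring alkene may compete, or proton transfer may move the enolate towards C5 before it is alkylated. The fallback removes the alkoxide from the rearrangement. Starting from 20, silylation (Me3SiOTf, Et3N, CH2Cl2, −78 °C) would give the trimethylsilyl ether of 20, F1. Heating F1 in toluene (110 to 150 °C, base-washed sealed tube) is a neutral siloxy-Cope rearrangement through the same chair and should give the ring-expanded trimethylsilyl enol ether F2; the equilibrium should lie on that side because a doubly allylic bond is traded for a conjugated diene and an enol ether. MeLi (THF, 0 °C) would then release the regiodefined lithium enolate F3, and alkylation with 21 at −78 °C returns to the route at 24.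

Step 25. Oxygen may be delivered to the wrong face of the trisubstituted C1(10) alkene if the ring shows its other face, or the first-formed vinyl oxirane may be opened by the carboxylic acid. The fallback replaces substrate control at that alkene by catalyst control and separates the two epoxidations. Starting from 41, a Shi epoxidation (D-fructose-derived ketone catalyst, KHSO5 as Oxone, K2CO3 buffer, MeCN–dimethoxymethane–water, 0 °C) should epoxidise only the E-trisubstituted alkene of the diene; by the spiro transition-state model it should give the (1R,10R)-oxirane, which is 42, now isolated. A separate hydroxyl-directed epoxidation of C2=C3 (mCPBA, 1.2 equiv, Na2HPO4, CH2Cl2, 0 °C) then returns to the route at 43. No compound outside the list is made.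

Step 16. E2 loss of the hindered C6 mesylate may outrun the intramolecular displacement, with the amine or the carboxylate acting as base. The fallback uses a neutral internal nucleophile instead of a carboxylate. Starting from 25, aminolysis of the allyl ester with Me2AlNMe2 (from AlMe3 and Me2NH·HCl, CH2Cl2, 0 °C to rt) would give the hydroxy dimethylamide F4, which cannot relactonise easily. Mesylation (MsCl, Et3N, CH2Cl2, −10 °C) would give the mesyloxy amide F5. Warming F5 in MeCN without base should let the amide oxygen displace the mesylate with inversion to the cyclic iminium ether mesylate F6, and hydrolysis with aqueous NaHCO3 returns to the route at 28.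

Further compounds
F1 | step 13 | trimethylsilyl ether of 20 | C[Si](C)(C)O[C@]1(/C=C/[Si](C)(C)Cc2ccccc2)[C@H](C(C)=C)C=C[C@]3(C)OC(C)(C)O[C@H]13
F2 | step 13 | ring-expanded trimethylsilyl enol ether (C6=C7, C8 silane, 1(10)E,2Z-diene) | C[Si](C)(C)O/C1=C\[C@@H]([Si](C)(C)Cc2ccccc2)C/C(C)=C/C=C\[C@]3(C)OC(C)(C)O[C@H]13
F3 | step 13 | lithium C6=C7 enolate | [Li+].[O-]/C1=C\[C@@H]([Si](C)(C)Cc2ccccc2)C/C(C)=C/C=C\[C@]3(C)OC(C)(C)O[C@H]13
F0 | step 25 | none | none
F4 | step 16 | hydroxy dimethylamide from 25 | O[C@@H]1[C@H](CC(=O)N(C)C)[C@@H]([Si](C)(C)Cc2ccccc2)C/C(C)=C/C=C\[C@]3(C)OC(C)(C)O[C@H]13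
F5 | step 16 | mesyloxy dimethylamide | CS(=O)(=O)O[C@@H]1[C@H](CC(=O)N(C)C)[C@@H]([Si](C)(C)Cc2ccccc2)C/C(C)=C/C=C\[C@]3(C)OC(C)(C)O[C@H]13
F6 | step 16 | cyclic iminium ether mesylate (C6 inverted) | C[N+](C)=C1O[C@H]2[C@H](C1)[C@@H]([Si](C)(C)Cc4ccccc4)C/C(C)=C/C=C\[C@]3(C)OC(C)(C)O[C@@H]32.CS(=O)(=O)[O-]
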